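## Analysis of the target

The target 11 is a depside: two benzene rings joined only by an aryl ester. Ring A is numbered C1 (CO2Me), C2 (OH), C3 (CH3), C4 (O-acyl), C5 (H), C6 (CH3). Ring B is numbered C1' (depside carbonyl), C2', C3', C4' (three adjacent OH), C5' (H), C6' (CH3). There is no stereocentre and no stereogenic double bond, so only constitution has to be controlled.

The sensitive groups are:
- the depside ester, an activated aryl ester that bases and strong nucleophiles cleave;
- the methyl ester on ring A;
- the 2',3',4'-triol of ring B, which is oxidised easily, above all as its phenolate.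

The difficulty is threefold. The oxygen at C3' must be placed between two existing hydroxyls on a pentasubstituted ring. The rings must be joined at O4 and not at O2. The vicinal triol must not be carried through many steps.

The strategy rests on C3' of ring B. It lies ortho to both the C2' and C4' hydroxyls, which is the position where a meta-dihydroxy benzoate accepts a formyl group. The lichen depside atranorin 9 differs from 11 only in having CHO instead of OH at C3'. A formyl group at C3' can therefore mark the position of the third oxygen and be exchanged for it in the last operation.

## Retrosynthetic reasoning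

**C3'–O bond (11 ⇒ 10 ⇒ 9).** The C3' hydroxyl is traced back to the formate 10, and this to the aldehyde 9. In the forward direction a peroxide adds to the formyl carbon, C3' migrates from carbon to oxygen, and the formate is hydrolysed in the same flask. The cut is made here because an oxygen electrophile cannot be directed cleanly to C3', whereas a carbon electrophile goes there readily. The gain is that the regiochemistry of the third oxygen is fixed by the formyl group. In addition, 9 needs no protecting groups, and the oxidisable triol appears only in the final flask. The forward reaction must oxidise the aldehyde without touching the depside ester or the new triol.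

**Depside ester (9 ⇒ 7 + 8).** The acyl C–O4 bond is cut, giving the acid 7 and the phenol 8. This is the only bond between the rings, and 8 is a purchasable compound that already contains ring A complete. Making this bond before the oxidation means the acid partner has only two phenols, each tied to a carbonyl group by a hydrogen bond, instead of a free triol. The forward reaction has to activate the carboxyl of 7 and acylate O4 of 8. O4 is the one hydroxyl of either partner that is not chelated.

**Carboxyl unmasking (7 ⇒ 6).** The acid 7 decarboxylates easily and would interfere with a Lewis-acid formylation, so the carboxyl is carried as a benzyl ester. Neutral hydrogenolysis removes it without base or heat.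

**C3–CHO bond (6 ⇒ 3 + 4, through 5).** The formyl carbon comes from 4 in a Lewis-acid-mediated aromatic substitution on 3. C3 is ortho to both hydroxyls, and chelation of the C2 hydroxyl to the ester fixes the ring bonds so that the C4 hydroxyl acts as an enol with C3 as its β-carbon. The forward reaction must favour C3 over C5.

**Benzyl ester (3 ⇒ 1 + 2).** The ester C–O bond is cut, giving the acid 1 and the halide 2. The forward reaction must alkylate the carboxylate and leave both phenols free.

## Alternatives that were turned down

**Alternative 1: ring A from acyclic esters.**
- Disconnection: ring A is opened at C1–C6 and C3–C4, giving methyl 3-oxopentanoate A1 and methyl (E)-but-2-enoate A2.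
- Forward key step: under alkoxide base, the C2 carbanion of A1 adds to the β-carbon of A2 (Michael addition). The ethyl-ketone α-carbon then closes onto the crotonate ester carbonyl (Claisen closure) to give the cyclohexanedione A3. A later dehydrogenation would aromatise A3 to 8.
- For: bulk starting materials; the substitution pattern of ring A follows from connectivity, with no aromatic regiochemistry to control.
- Against: ring A is not the difficult part of 11, and 8 can be bought. Two or three steps would be spent on it, and ring B, its three adjacent oxygens and the depside bond would remain unsolved.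
- Comparison: Alternative 1 is stronger on raw-material cost and on independence from a speciality phenol. The chosen strategy offers in its place a short route whose one demanding step addresses the C3' oxygen, the feature that sets 11 apart from common depsides.

**Alternative 2: Diels–Alder construction of ring B on the ester.**
- Disconnection: ring B is cut at C1'–C2' and C5'–C6', giving the but-2-ynoate ester of ring A, A4, and the tri-oxygenated bis-silyloxy diene A5.
- Forward key step: the nucleophilic CH2 terminus of A5 bonds to the methyl-bearing alkyne carbon of A4, and the ketene-acetal carbon bonds to the carbon α to the ester. Loss of methanol aromatises the adduct to the 3'-O-benzyl depside A6. Hydrogenolysis would then give 11.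
- For: convergent; the three oxygens arrive already in place and differentiated; the last step is reductive, so the triol never meets an oxidant.
- Against: A5 is a hydrolytically fragile bis-silyl ketene acetal that needs several steps from an α-benzyloxy β-keto ester. A tetrolate is a sluggish dienophile and would need heat that such a diene tolerates poorly. The free C2 hydroxyl of A4 would protonate or desilylate the diene unless it is protected. The aryl ynoate is itself an activated ester open to conjugate addition. The regiochemistry with a 2-alkoxy substituent on the diene is plausible but rests on polarisation arguments only.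
- Comparison: Alternative 2 is as strong or stronger in protecting the triol. The chosen strategy offers fewer steps, no fragile reagent, and a regiochemical marker (the formyl group) set by a classical substitution.

**Alternative 3: carboxylate O-arylation.**
- Disconnection: the O–C4 bond is cut with reversed polarity, giving the tribenzyl acid A7 and the aryl bromide A8.
- Forward key step: a light-driven, nickel-catalysed C–O cross-coupling joins the carboxylate of A7 to C4 of A8 and gives the perbenzylated depside A9. Global hydrogenolysis would then give 11.
- For: all phenols are masked, so no hydroxyl selectivity arises in the coupling, and the final step is again reductive.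
- Against: A7 is a 2,6-disubstituted, hindered carboxylate. A8 is an electron-rich bromide with an ortho methyl. These are the two features that slow both oxidative addition and C–O reductive elimination at nickel. A8 cannot be made from 8 without first removing the oxygen O4 that the coupling then restores. A7 still requires the trioxygenated ring B, so the C3' oxygen problem is postponed, not solved. The step count is roughly double.
- Comparison: Alternative 3 is stronger in avoiding any late oxidant. The chosen strategy uses the O4 oxygen already present in 8, forms the inter-ring bond by ordinary acylation, and needs no protecting group on either ring at the key step.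

Key step: step 5

Remark: 1 and 8 are taken as purchasable; 11 has no stereocentre; intermediate 5 is drawn as the neutral chloro ether although in the flask it is bound to titanium.

## Route

Step 1
Reactants: 1 orsellinic acid (2,4-dihydroxy-6-methylbenzoic acid); 2 benzyl bromide
Product: 3 benzyl orsellinate (benzyl 2,4-dihydroxy-6-methylbenzoate)
Conditions: BnBr (1.05 equiv), KHCO3 (1.1 equiv), DMF, rt
Reagents that add atoms: benzyl bromide (compound 2), BrCc1ccccc1
Why: Carboxylate O-alkylation (SN2); hydrogen carbonate deprotonates only the carboxylic acid and not the phenols, so only the carboxylate is benzylated, and room temperature avoids the easy decarboxylation of this ortho,para-dihydroxy acid.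

Step 2
Reactants: 3 benzyl orsellinate; 4 dichloromethyl methyl ether
Product: 6 benzyl haematommate (benzyl 3-formyl-2,4-dihydroxy-6-methylbenzoate), via chloro(methoxy)methyl arene 5 (not isolated)
Conditions: Cl2CHOMe (1.2 equiv), TiCl4 (3 equiv), CH2Cl2, −10 → 0 °C; then ice-cold 1 M HCl
Reagents that add atoms: dichloromethyl methyl ether (compound 4), COC(Cl)Cl; water, O
Why: Rieche formylation; the titanium phenoxide delivers the chloro(methoxy)carbenium electrophile ortho to oxygen, and C3 is ortho to both hydroxyls and is the enolic β-carbon of the C4 hydroxyl once the C2 hydroxyl is chelated to the ester, so attack at C3 should outweigh attack at C5, which also has the C6 methyl beside it. Aqueous acid then hydrolyses 5 to the aldehyde, whose oxygen comes from water.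

Step 3
Reactants: 6 benzyl haematommate
Product: 7 haematommic acid (3-formyl-2,4-dihydroxy-6-methylbenzoic acid)
Conditions: H2 (1 atm), 10% Pd/C, EtOAc, rt
Reagents that add atoms: none
Why: Hydrogenolysis of a benzyl ester; the benzylic C–O bond is cleaved much faster than the formyl group is reduced, because the aldehyde sits between two hydrogen-bonding hydroxyls and behaves as a vinylogous acid, and neutral conditions at room temperature avoid decarboxylation.

Step 4
Reactants: 7 haematommic acid; 8 methyl atrarate (methyl 2,4-dihydroxy-3,6-dimethylbenzoate)
Product: 9 atranorin (methyl 4-[(3-formyl-2,4-dihydroxy-6-methylbenzoyl)oxy]-2-hydroxy-3,6-dimethylbenzoate)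
Conditions: DCC (1.1 equiv), Et2O–toluene, 0 °C → rt
Reagents that add atoms: none
Why: Carbodiimide-mediated esterification of a phenol; the O-acylisourea of 7 should be taken up by the C4 hydroxyl of 8, the only hydroxyl in either partner not held in a hydrogen bond to a carbonyl group, whereas the C2 hydroxyl of 8 and both hydroxyls of 7 are chelated and flanked by substituents.

Step 5
Reactants: 9 atranorin
Product: 11 target depside CNP0249278.0 (methyl 2-hydroxy-3,6-dimethyl-4-[(2,3,4-trihydroxy-6-methylbenzoyl)oxy]benzoate), via aryl formate 10 (not isolated)
Conditions: 30% aq. H2O2 (1.3 equiv), B(OH)3 (5 equiv), H2SO4 (cat.), THF, Ar, rt; then aq. Na2S2O3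
Reagents that add atoms: hydrogen peroxide, OO
Why: Dakin oxidation, a Baeyer–Villiger-type oxidation of an ortho-hydroxy aryl aldehyde, run here in its acid-mediated hydrogen peroxide/boric acid form. Peroxide, activated as a peroxoborate, adds to the formyl carbon of 9, the most electrophilic and least hindered carbonyl in the molecule, giving a Criegee-type hydroxy-peroxy adduct. C3' then shifts from the formyl carbon to the proximal peroxide oxygen with loss of borate or water, which forms the C3'–O bond and gives formate 10; aryl migration is preferred over hydride migration because the hydroxyls at C2' and C4' flank C3' and stabilise the positive charge on the migrating carbon. Formate 10, a reactive aryl formate between two phenols, should be hydrolysed in the same acidic aqueous THF to 11 and formic acid. No ring is closed and no stereocentre is formed, so the step needs chemoselectivity only. The depside ester and the methyl ester are both 2,6-disubstituted benzoates, and without base there is no hydroperoxide anion to cleave them. Further oxidation of the new 2',3',4'-triol is held back by the near-stoichiometric amount of oxidant, the acidic medium that keeps the phenols protonated, the electron-withdrawing ester on ring B, and reversible binding of the vicinal hydroxyls as a borate ester until work-up.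

## Compound list

1 | orsellinic acid (2,4-dihydroxy-6-methylbenzoic acid) | Cc1cc(O)cc(O)c1C(=O)O | starting material
2 | benzyl bromide | BrCc1ccccc1 | starting material
3 | benzyl orsellinate (benzyl 2,4-dihydroxy-6-methylbenzoate) | Cc1cc(O)cc(O)c1C(=O)OCc1ccccc1 | intermediate
4 | dichloromethyl methyl ether | COC(Cl)Cl | starting material
5 | benzyl 3-[chloro(methoxy)methyl]-2,4-dihydroxy-6-methylbenzoate (racemic at the chloro(methoxy)methyl carbon, not isolated) | COC(Cl)c1c(O)cc(C)c(C(=O)OCc2ccccc2)c1O | intermediate
6 | benzyl haematommate (benzyl 3-formyl-2,4-dihydroxy-6-methylbenzoate) | Cc1cc(O)c(C=O)c(O)c1C(=O)OCc1ccccc1 | intermediate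
7 | haematommic acid (3-formyl-2,4-dihydroxy-6-methylbenzoic acid) | Cc1cc(O)c(C=O)c(O)c1C(=O)O | intermediate
8 | methyl atrarate (methyl 2,4-dihydroxy-3,6-dimethylbenzoate) | COC(=O)c1c(C)cc(O)c(C)c1O | starting material
9 | atranorin (methyl 4-[(3-formyl-2,4-dihydroxy-6-methylbenzoyl)oxy]-2-hydroxy-3,6-dimethylbenzoate) | COC(=O)c1c(C)cc(OC(=O)c2c(C)cc(O)c(C=O)c2O)c(C)c1O | intermediate
10 | methyl 4-{[3-(formyloxy)-2,4-dihydroxy-6-methylbenzoyl]oxy}-2-hydroxy-3,6-dimethylbenzoate (aryl formate, not isolated) | COC(=O)c1c(C)cc(OC(=O)c2c(C)cc(O)c(OC=O)c2O)c(C)c1O | intermediate
11 | CNP0249278.0 (methyl 2-hydroxy-3,6-dimethyl-4-[(2,3,4-trihydroxy-6-methylbenzoyl)oxy]benzoate) | COC(=O)c1c(C)cc(OC(=O)c2c(C)cc(O)c(O)c2O)c(C)c1O | target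

## Step count and risk

Total step count: 5. Longest linear sequence: 5 steps (1 → 3 → 6 → 7 → 9 → 11); 8 enters at step 4.

**Step 5 (key step).**
- What may go wrong: perhydrolysis of the depside ester, or further oxidation of the newly formed triol by residual peroxide or air. The peroxide may also add slowly, because the formyl group is hydrogen-bonded on both sides and is a weak electrophile.
- Fallback, from 9 back to 11: the C4' hydroxyl of 9 is the most acidic and is held by a single hydrogen bond. It would be benzylated (BnBr, K2CO3, acetone, rt) to give 4'-O-benzylatranorin F1. The formyl group of F1, now chelated on one side only, would be oxidised with mCPBA in CH2Cl2 at 0 °C, an anhydrous peracid Baeyer–Villiger oxidation with no nucleophilic peroxide present, to give the aryl formate F2. Methanolysis of the formate (MeOH, Et3N cat., 0 °C) would give the 4'-O-benzyl-2',3'-diol F3. Hydrogenolysis (H2, Pd/C, EtOAc) would then release 11 under reducing conditions, so the free triol never meets an oxidant.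

**Step 2.**
- What may go wrong: competing formylation at C5, because both open ring positions are ortho to the C4 hydroxyl, and partial loss of the benzyl ester under the strong Lewis acid.
- Fallback, from 3 back to 7: 3 would be brominated (NBS, CH2Cl2, 0 °C). Halogenation is expected para to the chelated C2 hydroxyl, giving benzyl 5-bromoorsellinate F4. With C5 blocked, formylation under the conditions of step 2 can occur only between the hydroxyls. It would pass through the chloro(methoxy)methyl arene F5 and give the bromo aldehyde F6. Hydrogenolysis with H2, Pd/C and NaOAc in EtOAc–MeOH would remove the benzyl group and the bromine together and give 7.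

**Step 4.**
- What may go wrong: self-condensation of 7 through its own C4 hydroxyl, rearrangement of the O-acylisourea to an unreactive N-acylurea before the hindered phenol attacks, or some acylation at O2 of 8.
- Fallback, from 6 back to 9: the C4 hydroxyl of 6 would be silylated (TBSCl, imidazole, DMF) to give the silyl ether F7. Hydrogenolysis (H2, Pd/C, EtOAc) would give the acid F8, whose only free hydroxyl is chelated on both sides. This acid can be coupled with 8 under DMAP catalysis (DCC, DMAP cat., CH2Cl2) to give 4'-O-silylated atranorin F9. Desilylation with HF·pyridine in THF would return 9.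

## Further compounds

F1 | step 5 | methyl 4-{[4-(benzyloxy)-3-formyl-2-hydroxy-6-methylbenzoyl]oxy}-2-hydroxy-3,6-dimethylbenzoate (4'-O-benzylatranorin) | COC(=O)c1c(C)cc(OC(=O)c2c(C)cc(OCc3ccccc3)c(C=O)c2O)c(C)c1O
F2 | step 5 | methyl 4-{[4-(benzyloxy)-3-(formyloxy)-2-hydroxy-6-methylbenzoyl]oxy}-2-hydroxy-3,6-dimethylbenzoate | COC(=O)c1c(C)cc(OC(=O)c2c(C)cc(OCc3ccccc3)c(OC=O)c2O)c(C)c1O
F3 | step 5 | methyl 4-{[4-(benzyloxy)-2,3-dihydroxy-6-methylbenzoyl]oxy}-2-hydroxy-3,6-dimethylbenzoate | COC(=O)c1c(C)cc(OC(=O)c2c(C)cc(OCc3ccccc3)c(O)c2O)c(C)c1O
F4 | step 2 | benzyl 3-bromo-4,6-dihydroxy-2-methylbenzoate (benzyl 5-bromoorsellinate) | Cc1c(Br)c(O)cc(O)c1C(=O)OCc1ccccc1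
F5 | step 2 | benzyl 3-bromo-5-[chloro(methoxy)methyl]-4,6-dihydroxy-2-methylbenzoate (not isolated) | COC(Cl)c1c(O)c(Br)c(C)c(C(=O)OCc2ccccc2)c1O
F6 | step 2 | benzyl 3-bromo-5-formyl-4,6-dihydroxy-2-methylbenzoate | Cc1c(Br)c(O)c(C=O)c(O)c1C(=O)OCc1ccccc1
F7 | step 4 | benzyl 4-[(tert-butyldimethylsilyl)oxy]-3-formyl-2-hydroxy-6-methylbenzoate | Cc1cc(O[Si](C)(C)C(C)(C)C)c(C=O)c(O)c1C(=O)OCc1ccccc1
F8 | step 4 | 4-[(tert-butyldimethylsilyl)oxy]-3-formyl-2-hydroxy-6-methylbenzoic acid | Cc1cc(O[Si](C)(C)C(C)(C)C)c(C=O)c(O)c1C(=O)O
F9 | step 4 | methyl 4-({4-[(tert-butyldimethylsilyl)oxy]-3-formyl-2-hydroxy-6-methylbenzoyl}oxy)-2-hydroxy-3,6-dimethylbenzoate | COC(=O)c1c(C)cc(OC(=O)c2c(C)cc(O[Si](C)(C)C(C)(C)C)c(C=O)c2O)c(C)c1O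
A1 | alternative 1 | methyl 3-oxopentanoate | CCC(=O)CC(=O)OC
A2 | alternative 1 | methyl (E)-but-2-enoate | C/C=C/C(=O)OC
A3 | alternative 1 | methyl 3,6-dimethyl-2,4-dioxocyclohexane-1-carboxylate (mixture of tautomers and diastereomers) | COC(=O)C1C(C)CC(=O)C(C)C1=O
A4 | alternative 2 | methyl 4-(but-2-ynoyloxy)-2-hydroxy-3,6-dimethylbenzoate | COC(=O)c1c(C)cc(OC(=O)C#CC)c(C)c1O
A5 | alternative 2 | 2-(benzyloxy)-1-methoxy-1,3-bis(trimethylsilyloxy)buta-1,3-diene (double-bond geometry not defined) | C=C(O[Si](C)(C)C)C(OCc1ccccc1)=C(OC)O[Si](C)(C)C
A6 | alternative 2 | methyl 4-{[3-(benzyloxy)-2,4-dihydroxy-6-methylbenzoyl]oxy}-2-hydroxy-3,6-dimethylbenzoate | COC(=O)c1c(C)cc(OC(=O)c2c(C)cc(O)c(OCc3ccccc3)c2O)c(C)c1O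
A7 | alternative 3 | 2,3,4-tris(benzyloxy)-6-methylbenzoic acid | Cc1cc(OCc2ccccc2)c(OCc2ccccc2)c(OCc2ccccc2)c1C(=O)O
A8 | alternative 3 | methyl 2-(benzyloxy)-4-bromo-3,6-dimethylbenzoate | COC(=O)c1c(C)cc(Br)c(C)c1OCc1ccccc1
A9 | alternative 3 | methyl 2-(benzyloxy)-3,6-dimethyl-4-{[2,3,4-tris(benzyloxy)-6-methylbenzoyl]oxy}benzoate | COC(=O)c1c(C)cc(OC(=O)c2c(C)cc(OCc3ccccc3)c(OCc3ccccc3)c2OCc2ccccc2)c(C)c1OCc1ccccc1
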